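**Retrosynthetic overview**

1. Target 37 ⇐ silyl ether 36 ⇐ dienyl ester 33: the cyclopentene (ring C) and the δ-lactone (ring D) are opened together at C1–C2 and C3–C4 by a cationic (3+2) annulation.
2. Enabling feature: ring C is a cis-1,4-bis(acyloxy)cyclopent-2-ene. Its tetrasubstituted C1=C5 alkene lies between C4 (methyl, lactone O) and C2 (OAc), and the six-membered lactone D ties C4–O to C3 through C12′–C11′–C13′. This maps onto a C4–C5–C1 acyloxyallyl cation and a tethered (Z)-C3=C2 enol acetate.
3. 33 ⇐ Ru-catalysed Markovnikov addition of acid 32 to the terminal alkyne (C4≡C15) of enyne 16.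
4. 16 ⇐ Rh-carbenoid [4+3] (C10 set by catalysis), hydroboration/lactonisation (C7, C8 relayed), ester → alkyne, α-methylenation. 32 ⇐ relay-Heck arylation (side-chain centre), Reformatsky–Negishi coupling, enantioselective α-propargylation (C11′), Z-selective hydro-acetoxylation.
5. Ring order: B (seven-membered) → A (α-methylene-γ-lactone) → C and D in one operation; the arene is bought.

Key step: step 23

Assumption: guaiane numbering is used for the sesquiterpenoid half (C1–C15) and primed numbers for the aryl half (C11′ = ArCH, C12′ = its C=O, C13′ = CH2). Where a chiral catalyst or ligand is named, the enantiomer meant is the one that gives the stated configuration according to the established model for that reaction.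

**Route**

Step 1
Reactants: 1 buta-2,3-dien-1-ol; 2 triethyl orthoacetate
Product: 4 ethyl 3-methylidenepent-4-enoate, via mixed ketene acetal 3 (not isolated)
Conditions: 2 (5 equiv), EtCO2H (cat.), 140 °C, EtOH distilled off
Reagents that add atoms: none
Why: Johnson–Claisen rearrangement; the allenylmethyl ketene acetal 3 undergoes the [3,3] shift onto the central allene carbon, which should give the 2-substituted 1,3-diene directly (no stereocentre).

Step 2
Reactants: 5 methyl (3E)-pent-3-enoate
Product: 6 methyl (3E)-2-diazopent-3-enoate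
Conditions: p-ABSA, DBU, MeCN, 0 °C
Reagents that add atoms: 4-acetamidobenzenesulfonyl azide, CC(=O)Nc1ccc(cc1)S(=O)(=O)N=[N+]=[N-]
Why: Regitz diazo transfer to a β,γ-unsaturated ester is the standard entry to vinyldiazoacetates, and the E geometry is kept.

Step 3
Reactants: 4 ethyl 3-methylidenepent-4-enoate; 6 methyl (3E)-2-diazopent-3-enoate
Product: 8 methyl (3S)-6-(2-ethoxy-2-oxoethyl)-3-methylcyclohepta-1,5-diene-1-carboxylate, via cis-divinylcyclopropane 7 (not isolated)
Conditions: Rh2(S-DOSP)4 (1 mol %), pentane, −40 °C → rt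
Reagents that add atoms: none
Why: Davies tandem cyclopropanation/Cope rearrangement (formal [4+3]); the Rh vinylcarbenoid should attack the CH2 end of the more substituted alkene of 4 (as electrophiles do with isoprene), the catalyst sets the cyclopropane configuration, and the boat Cope rearrangement relays it with the (E)-propenyl geometry to C3 (S).

Step 4
Reactants: 8 cycloheptadiene diester
Product: 10 methyl (3aR,7S,8aS)-7-methyl-2-oxo-3,3a,4,7,8,8a-hexahydro-2H-cyclohepta[b]furan-5-carboxylate (trans-fused lactone), via hydroxy diester 9 (not isolated)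
Conditions: 9-BBN, THF, 60 °C; NaBO3·4H2O, THF/H2O, rt; TsOH (cat.), PhMe, 50 °C
Reagents that add atoms: sodium perborate, [Na+].[Na+].O[B-]1(O)OO[B-](O)(O)OO1
Why: hydroboration–oxidation then lactonisation; boron should go to the CH end of the isolated trisubstituted alkene (the enoate is inert), syn addition gives the trans OH/CH2CO2Et pair, and approach anti to the 1,3-related C3 methyl should set (5S,6R).

Step 5
Reactants: 10 lactone ester
Product: 11 3-[(dimethylamino)methyl] lactone ester (Mannich base, C3 epimers)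
Conditions: LiHMDS, THF, −78 °C; CH2=NMe2+ I−, −78 → 0 °C
Reagents that add atoms: Eschenmoser's salt, C=[N+](C)C.[I-]
Why: Mannich aminomethylation of the kinetic lactone enolate installs the masked α-methylene group in a form that survives hydride and base; the new centre is removed later.

Step 6
Reactants: 11 Mannich base ester
Product: 12 allylic alcohol lactol
Conditions: DIBAL-H (4 equiv), CH2Cl2, −78 °C; Rochelle salt
Reagents that add atoms: none
Why: DIBAL-H reduction takes the enoate to the allylic alcohol and the lactone only to the lactol; the ester cannot be reduced selectively, so the lactone is re-formed in the next step.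

Step 7
Reactants: 12 allylic alcohol lactol
Product: 13 enal lactone
Conditions: TPAP (5 mol %), NMO, 4 Å MS, CH2Cl2, rt
Reagents that add atoms: none
Why: Ley–Griffith oxidation converts the allylic alcohol to the enal and the lactol back to the lactone in one operation and tolerates the tertiary amine.

Step 8
Reactants: 13 enal lactone
Product: 14 (3aR,7S,8aS)-3-[(dimethylamino)methyl]-5-ethynyl-7-methyl-3,3a,4,7,8,8a-hexahydro-2H-cyclohepta[b]furan-2-one
Conditions: MeC(O)C(N2)P(O)(OMe)2, K2CO3, MeOH, 0 °C → rt; work-up at pH 4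
Reagents that add atoms: dimethyl (1-diazo-2-oxopropyl)phosphonate, COP(=O)(OC)C(=[N+]=[N-])C(C)=O
Why: Seyferth–Gilbert homologation with the Ohira–Bestmann reagent should convert the enal into the conjugated enyne; any methanolysed lactone re-closes on the mildly acidic work-up.

Step 9
Reactants: 14 enyne Mannich base
Product: 16 (3aR,7S,8aS)-5-ethynyl-7-methyl-3-methylidene-3,3a,4,7,8,8a-hexahydro-2H-cyclohepta[b]furan-2-one, via trimethylammonium iodide 15 (not isolated)
Conditions: MeI, THF, rt; then aq. NaHCO3, CH2Cl2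
Reagents that add atoms: none
Why: quaternisation and β-elimination of trimethylamine is the standard mild unmasking of an α-methylene lactone and leaves the enyne untouched.

Step 10
Reactants: 17 methyl 2-amino-4-bromobenzoate
Product: 18 5-bromo-2-(methoxycarbonyl)benzenediazonium tetrafluoroborate
Conditions: NaNO2, 48% aq. HBF4, 0 °C
Reagents that add atoms: sodium nitrite, [Na+].[O-]N=O; tetrafluoroboric acid, [H+].F[B-](F)(F)F
Why: diazotisation of an electron-poor aniline should give an isolable diazonium tetrafluoroborate for the Heck–Matsuda step.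

Step 11
Reactants: 18 arenediazonium salt; 19 (3Z)-pent-3-en-1-ol
Product: 21 methyl 4-bromo-2-[(2R)-5-hydroxypentan-2-yl]benzoate, via aldehyde 20 (not isolated)
Conditions: Pd2(dba)3 (3 mol %), (S)-tBu-PyrOx(5-CF3) (8 mol %), DMF, rt; then NaBH4, MeOH, 0 °C
Reagents that add atoms: none
Why: enantioselective redox-relay Heck–Matsuda arylation; the aryl group should add to the alkene carbon remote from OH, Pd walks to the carbinol to release the aldehyde, the chiral PyrOx ligand sets the benzylic centre (R), and the aryl bromide is untouched at rt.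

Step 12
Reactants: 21 hydroxy ester
Product: 22 methyl 4-bromo-2-[(2R)-5-(tert-butyldimethylsilyloxy)pentan-2-yl]benzoate
Conditions: TBSCl, imidazole, DMF, rt
Reagents that add atoms: tert-butyldimethylsilyl chloride, CC(C)(C)[Si](C)(C)Cl
Why: silylation protects the side-chain alcohol against the hydride and organolithium steps that follow.

Step 13
Reactants: 22 silyl ether ester
Product: 23 {4-bromo-2-[(2R)-5-(tert-butyldimethylsilyloxy)pentan-2-yl]phenyl}methanol
Conditions: DIBAL-H, CH2Cl2, −78 → 0 °C
Reagents that add atoms: none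
Why: DIBAL-H reduction of the benzoate gives the benzylic alcohol without touching the aryl bromide or the silyl ether.

Step 14
Reactants: 23 benzylic alcohol
Product: 24 aryl bromide bis-silyl ether (benzylic OTBDPS, side-chain OTBS)
Conditions: TBDPSCl, imidazole, DMF, rt
Reagents that add atoms: tert-butyldiphenylsilyl chloride, CC(C)(C)[Si](Cl)(c1ccccc1)c1ccccc1
Why: silylation with the acid-stable TBDPS group, which is meant to outlast the later HCl and Tf2NH steps and come off last with fluoride.

Step 15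
Reactants: 24 aryl bromide
Product: 25 ethyl 2-{4-[(tert-butyldiphenylsilyloxy)methyl]-3-[(2R)-5-(tert-butyldimethylsilyloxy)pentan-2-yl]phenyl}acetate
Conditions: BrZnCH2CO2Et (from BrCH2CO2Et, Zn), Pd2(dba)3 (2 mol %), XPhos (4 mol %), THF, 60 °C
Reagents that add atoms: (2-ethoxy-2-oxoethyl)zinc bromide, CCOC(=O)C[Zn]Br
Why: Pd-catalysed Reformatsky–Negishi α-arylation of a zinc ester enolate is reliable for unhindered aryl bromides and tolerates silyl ethers.

Step 16
Reactants: 25 ethyl arylacetate
Product: 26 arylacetic acid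
Conditions: LiOH, THF/MeOH/H2O, rt; then 1 M HCl to pH 3
Reagents that add atoms: lithium hydroxide, [Li+].[OH-]
Why: saponification gives the free acid needed for enediolate formation.

Step 17
Reactants: 26 arylacetic acid
Product: 28 (2R)-2-{4-[(tert-butyldiphenylsilyloxy)methyl]-3-[(2R)-5-hydroxypentan-2-yl]phenyl}pent-4-ynoic acid, via TBS-protected alkylated acid 27 (not isolated)
Conditions: n-BuLi (4 equiv), chiral tetraamine 1,3-bis{[(S)-1-phenyl-2-(piperidin-1-yl)ethyl]amino}propane (1.05 equiv), THF, 0 °C; propargyl bromide, −78 °C; then 1 M HCl, THF, rt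
Reagents that add atoms: propargyl bromide, C#CCBr
Why: direct enantioselective alkylation of the arylacetic acid enediolate within a chiral lithium amide aggregate should set C11′ (R), and the acidic work-up recovers the amine and cleaves only the primary TBS ether.

Step 18
Reactants: 28 hydroxy acid
Product: 29 allyl (2R)-pent-4-ynoate
Conditions: allyl bromide, KHCO3, DMF, rt
Reagents that add atoms: allyl bromide, C=CCBr
Why: O-alkylation of the carboxylate under weakly basic conditions masks the acid (which would otherwise cyclise onto the alkyne under Ru) without alkylating the alcohol or epimerising C11′.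

Step 19
Reactants: 29 hydroxy allyl ester
Product: 30 allyl (2R)-2-{3-[(2R)-5-acetoxypentan-2-yl]-4-[(tert-butyldiphenylsilyloxy)methyl]phenyl}pent-4-ynoate
Conditions: Ac2O, pyridine, DMAP (cat.), CH2Cl2, 0 °C
Reagents that add atoms: acetic anhydride, CC(=O)OC(C)=O
Why: acetylation installs the side-chain acetate of the target after the last strongly basic step.

Step 20
Reactants: 30 alkyne allyl ester
Product: 31 allyl (2R,4Z)-5-acetoxy-2-arylpent-4-enoate
Conditions: [RuCl2(p-cymene)]2 (1 mol %), P(4-ClC6H4)3 (3 mol %), DMAP (4 mol %), AcOH, PhMe, 60 °C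
Reagents that add atoms: acetic acid, CC(=O)O
Why: Ru-catalysed anti-Markovnikov hydro-acyloxylation of the terminal alkyne (via a Ru vinylidene) should give the (Z)-enol acetate selectively under near-neutral conditions.

Step 21
Reactants: 31 allyl ester
Product: 32 (2R,4Z)-5-acetoxy-2-{3-[(2R)-5-acetoxypentan-2-yl]-4-[(tert-butyldiphenylsilyloxy)methyl]phenyl}pent-4-enoic acid
Conditions: Pd(PPh3)4 (5 mol %), PhSiH3, CH2Cl2, rt
Reagents that add atoms: none
Why: Pd(0)-catalysed deallylation with a hydride scavenger frees the acid under neutral conditions that spare the enol acetate, the acetate and the α-aryl stereocentre.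

Step 22
Reactants: 16 enyne lactone; 32 acid
Product: 33 dienyl ester (2-acyloxy-1,3-diene: the C4 enol ester of 32 on the cycloheptene)
Conditions: [RuCl2(p-cymene)]2 (1 mol %), P(2-furyl)3 (2 mol %), Na2CO3 (2 mol %), PhMe, 50 °C
Reagents that add atoms: none
Why: Ru-catalysed Markovnikov addition of a carboxylic acid to the terminal alkyne of a conjugated enyne is a known route to 2-acyloxy-1,3-dienes and uses only catalytic base, so C11′ should not epimerise.

Step 23
Reactants: 33 dienyl ester
Product: 36 O-TBDPS-protected target (rings C and D formed), via acyloxyallyl cation 34 (not isolated), via lactone acetoxycarbenium ion 35 (not isolated)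
Conditions: Tf2NH (20 mol %), 4 Å MS, CH2Cl2, −78 → −40 °C
Reagents that add atoms: none
Why: Proposed new method: protonation of the 2-acyloxy-1,3-diene at its CH2 terminus gives the tertiary 1-acyloxyallyl cation 34 (C4–C5–C1), which is captured at C4 by the β-carbon (C3) of the tethered (Z)-enol acetate; the resulting acetoxycarbenium ion 35 at C2 is trapped by the C1=C5 alkene, and loss of H-1 returns the proton, a stepwise cationic (3+2) annulation whose closest precedents are Prins cyclisations with enol acetates as π-nucleophiles towards oxocarbenium ions and allyl-cation (3+2) captures by enol ethers in interrupted Nazarov reactions. Ring D closes in a Prins-type 6-endo mode onto the C4=O+ unit (the three-atom ester tether allows no other ring size, since attack at C1 would need an eight-membered ring), and ring C closes by 5-endo attack of C1 on the C2 carbenium centre to give a tertiary C5 cation. C4, C3 and C2 are set together in a compact suprafacial arrangement: the enol acetate lies over the face of the allyl cation opposite to the C10 methyl and the C7–C11 bond, with the tether and the acetoxy group pointing away from the seven-membered ring, which puts the lactone oxygen, C13′ and the acetate on one face and the C4 methyl on the other. The C/D cis-fusion is enforced by the tether, and the Z geometry of the enol acetate should become the cis relation of C2–OAc and C3–CH2 because the short-lived acetoxycarbenium ion collapses before the C2–C3 bond rotates; the C11′ aryl group sits pseudo-equatorial in the forming lactone and is not touched. The step needs protonation of the diene rather than the isolated, less basic enol acetate (the diene gives the more stabilised tertiary allylic acyloxycarbenium ion), a catalytic non-nucleophilic acid at low temperature so that the tertiary allylic lactone and the silyl ether survive, and loss of H-1 rather than H-6. That last selectivity is secured because H-1 lies syn to the C2 acetate, which can act as internal base, and the product is the tetrasubstituted alkene.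

Step 24
Reactants: 36 silyl ether
Product: 37 target CNP0205574.1
Conditions: HF·pyridine, pyridine, THF, 0 °C → rt
Reagents that add atoms: none
Why: buffered fluoride desilylation removes the TBDPS group without touching the acetates, the lactones or the α-methylene lactone.

**Compound list**

1 | buta-2,3-dien-1-ol | C=C=CCO | starting material
2 | triethyl orthoacetate | CCOC(C)(OCC)OCC | starting material
3 | 1-(buta-2,3-dien-1-yloxy)-1-ethoxyethene (mixed ketene acetal) | C=C(OCC)OCC=C=C | intermediate
4 | ethyl 3-methylidenepent-4-enoate | CCOC(=O)CC(=C)C=C | intermediate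
5 | methyl (3E)-pent-3-enoate | COC(=O)C/C=C/C | starting material
6 | methyl (3E)-2-diazopent-3-enoate | COC(=O)C(=[N+]=[N-])/C=C/C | intermediate
7 | methyl (1S,2R)-2-(2-ethoxy-2-oxoethyl)-2-ethenyl-1-[(1E)-prop-1-en-1-yl]cyclopropane-1-carboxylate | COC(=O)[C@]1(/C=C/C)C[C@@]1(CC(=O)OCC)C=C | intermediate
8 | methyl (3S)-6-(2-ethoxy-2-oxoethyl)-3-methylcyclohepta-1,5-diene-1-carboxylate | COC(=O)C1=C[C@@H](C)CC=C(CC(=O)OCC)C1 | intermediate
9 | methyl (3S,5S,6R)-6-(2-ethoxy-2-oxoethyl)-5-hydroxy-3-methylcyclohept-1-ene-1-carboxylate | COC(=O)C1=C[C@@H](C)C[C@H](O)[C@@H](CC(=O)OCC)C1 | intermediate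
10 | methyl (3aR,7S,8aS)-7-methyl-2-oxo-3,3a,4,7,8,8a-hexahydro-2H-cyclohepta[b]furan-5-carboxylate | COC(=O)C1=C[C@@H](C)C[C@@H]2OC(=O)C[C@H]2C1 | intermediate
11 | methyl (3aR,7S,8aS)-3-[(dimethylamino)methyl]-7-methyl-2-oxo-3,3a,4,7,8,8a-hexahydro-2H-cyclohepta[b]furan-5-carboxylate (C3 epimers) | COC(=O)C1=C[C@@H](C)C[C@@H]2OC(=O)C(CN(C)C)[C@H]2C1 | intermediate
12 | (3aR,7S,8aS)-3-[(dimethylamino)methyl]-5-(hydroxymethyl)-7-methyl-3,3a,4,7,8,8a-hexahydro-2H-cyclohepta[b]furan-2-ol (lactol, anomers) | OCC1=C[C@@H](C)C[C@@H]2OC(O)C(CN(C)C)[C@H]2C1 | intermediate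
13 | (3aR,7S,8aS)-3-[(dimethylamino)methyl]-7-methyl-2-oxo-3,3a,4,7,8,8a-hexahydro-2H-cyclohepta[b]furan-5-carbaldehyde | O=CC1=C[C@@H](C)C[C@@H]2OC(=O)C(CN(C)C)[C@H]2C1 | intermediate
14 | (3aR,7S,8aS)-3-[(dimethylamino)methyl]-5-ethynyl-7-methyl-3,3a,4,7,8,8a-hexahydro-2H-cyclohepta[b]furan-2-one | C#CC1=C[C@@H](C)C[C@@H]2OC(=O)C(CN(C)C)[C@H]2C1 | intermediate
15 | [(3aR,7S,8aS)-5-ethynyl-7-methyl-2-oxo-3,3a,4,7,8,8a-hexahydro-2H-cyclohepta[b]furan-3-yl]methyl(trimethyl)ammonium iodide | C[N+](C)(C)CC1C(=O)O[C@H]2C[C@H](C)C=C(C#C)C[C@H]12.[I-] | intermediate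
16 | (3aR,7S,8aS)-5-ethynyl-7-methyl-3-methylidene-3,3a,4,7,8,8a-hexahydro-2H-cyclohepta[b]furan-2-one | C=C1C(=O)O[C@H]2C[C@H](C)C=C(C#C)C[C@H]12 | intermediate
17 | methyl 2-amino-4-bromobenzoate | COC(=O)c1ccc(Br)cc1N | starting material
18 | 5-bromo-2-(methoxycarbonyl)benzenediazonium tetrafluoroborate | COC(=O)c1ccc(Br)cc1[N+]#N.F[B-](F)(F)F | intermediate
19 | (3Z)-pent-3-en-1-ol | C/C=C\CCO | starting material
20 | methyl 4-bromo-2-[(2R)-5-oxopentan-2-yl]benzoate | COC(=O)c1ccc(Br)cc1[C@H](C)CCC=O | intermediate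
21 | methyl 4-bromo-2-[(2R)-5-hydroxypentan-2-yl]benzoate | COC(=O)c1ccc(Br)cc1[C@H](C)CCCO | intermediate
22 | methyl 4-bromo-2-[(2R)-5-(tert-butyldimethylsilyloxy)pentan-2-yl]benzoate | COC(=O)c1ccc(Br)cc1[C@H](C)CCCO[Si](C)(C)C(C)(C)C | intermediate
23 | {4-bromo-2-[(2R)-5-(tert-butyldimethylsilyloxy)pentan-2-yl]phenyl}methanol | OCc1ccc(Br)cc1[C@H](C)CCCO[Si](C)(C)C(C)(C)C | intermediate
24 | ({4-bromo-2-[(2R)-5-(tert-butyldimethylsilyloxy)pentan-2-yl]phenyl}methoxy)(tert-butyl)diphenylsilane | CC(C)(C)[Si](OCc1ccc(Br)cc1[C@H](C)CCCO[Si](C)(C)C(C)(C)C)(c1ccccc1)c1ccccc1 | intermediate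
25 | ethyl 2-{4-[(tert-butyldiphenylsilyloxy)methyl]-3-[(2R)-5-(tert-butyldimethylsilyloxy)pentan-2-yl]phenyl}acetate | CCOC(=O)Cc1ccc(CO[Si](c2ccccc2)(c2ccccc2)C(C)(C)C)c([C@H](C)CCCO[Si](C)(C)C(C)(C)C)c1 | intermediate
26 | 2-{4-[(tert-butyldiphenylsilyloxy)methyl]-3-[(2R)-5-(tert-butyldimethylsilyloxy)pentan-2-yl]phenyl}acetic acid | OC(=O)Cc1ccc(CO[Si](c2ccccc2)(c2ccccc2)C(C)(C)C)c([C@H](C)CCCO[Si](C)(C)C(C)(C)C)c1 | intermediate
27 | (2R)-2-{4-[(tert-butyldiphenylsilyloxy)methyl]-3-[(2R)-5-(tert-butyldimethylsilyloxy)pentan-2-yl]phenyl}pent-4-ynoic acid | OC(=O)[C@@H](c1ccc(CO[Si](c2ccccc2)(c2ccccc2)C(C)(C)C)c([C@H](C)CCCO[Si](C)(C)C(C)(C)C)c1)CC#C | intermediate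
28 | (2R)-2-{4-[(tert-butyldiphenylsilyloxy)methyl]-3-[(2R)-5-hydroxypentan-2-yl]phenyl}pent-4-ynoic acid | OC(=O)[C@@H](c1ccc(CO[Si](c2ccccc2)(c2ccccc2)C(C)(C)C)c([C@H](C)CCCO)c1)CC#C | intermediate
29 | prop-2-en-1-yl (2R)-2-{4-[(tert-butyldiphenylsilyloxy)methyl]-3-[(2R)-5-hydroxypentan-2-yl]phenyl}pent-4-ynoate | C=CCOC(=O)[C@@H](c1ccc(CO[Si](c2ccccc2)(c2ccccc2)C(C)(C)C)c([C@H](C)CCCO)c1)CC#C | intermediate
30 | prop-2-en-1-yl (2R)-2-{3-[(2R)-5-acetoxypentan-2-yl]-4-[(tert-butyldiphenylsilyloxy)methyl]phenyl}pent-4-ynoate | C=CCOC(=O)[C@@H](c1ccc(CO[Si](c2ccccc2)(c2ccccc2)C(C)(C)C)c([C@H](C)CCCOC(C)=O)c1)CC#C | intermediate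
31 | prop-2-en-1-yl (2R,4Z)-5-acetoxy-2-{3-[(2R)-5-acetoxypentan-2-yl]-4-[(tert-butyldiphenylsilyloxy)methyl]phenyl}pent-4-enoate | C=CCOC(=O)[C@@H](c1ccc(CO[Si](c2ccccc2)(c2ccccc2)C(C)(C)C)c([C@H](C)CCCOC(C)=O)c1)C/C=C\OC(C)=O | intermediate
32 | (2R,4Z)-5-acetoxy-2-{3-[(2R)-5-acetoxypentan-2-yl]-4-[(tert-butyldiphenylsilyloxy)methyl]phenyl}pent-4-enoic acid | OC(=O)[C@@H](c1ccc(CO[Si](c2ccccc2)(c2ccccc2)C(C)(C)C)c([C@H](C)CCCOC(C)=O)c1)C/C=C\OC(C)=O | intermediate
33 | 1-[(3aR,7S,8aS)-7-methyl-3-methylidene-2-oxo-3,3a,4,7,8,8a-hexahydro-2H-cyclohepta[b]furan-5-yl]ethenyl ester of acid 32 (dienyl ester) | C=C1C(=O)O[C@H]2C[C@H](C)C=C(C(=C)OC(=O)[C@@H](c3ccc(CO[Si](c4ccccc4)(c4ccccc4)C(C)(C)C)c([C@H](C)CCCOC(C)=O)c3)C/C=C\OC(C)=O)C[C@H]12 | intermediate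
34 | 1-acyloxyallyl cation formed by C15-protonation of 33 (charge shown at C4) | C=C1C(=O)O[C@H]2C[C@H](C)C=C([C+](C)OC(=O)[C@@H](c3ccc(CO[Si](c4ccccc4)(c4ccccc4)C(C)(C)C)c([C@H](C)CCCOC(C)=O)c3)C/C=C\OC(C)=O)C[C@H]12 | intermediate
35 | δ-lactone (ring D closed) carrying the C2 acetoxycarbenium ion | C=C1C(=O)O[C@H]2C[C@H](C)C=C(C[C@H]12)[C@@]1(C)OC(=O)[C@@H](c2ccc(CO[Si](c3ccccc3)(c3ccccc3)C(C)(C)C)c([C@H](C)CCCOC(C)=O)c2)C[C@H]1[CH+]OC(C)=O | intermediate
36 | benzylic O-tert-butyldiphenylsilyl ether of the target | C=C1C(=O)O[C@H]2C[C@H](C)C3=C(C[C@H]12)[C@@]1(C)OC(=O)[C@@H](c2ccc(CO[Si](c4ccccc4)(c4ccccc4)C(C)(C)C)c([C@H](C)CCCOC(C)=O)c2)C[C@H]1[C@H]3OC(C)=O | intermediate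
37 | CNP0205574.1 | C=C1C(=O)O[C@H]2C[C@H](C)C3=C(C[C@H]12)[C@@]1(C)OC(=O)[C@@H](c2ccc(CO)c([C@H](C)CCCOC(C)=O)c2)C[C@H]1[C@H]3OC(C)=O | target

**Step count and risks**

Total step count: 24. Longest linear sequence: 15 steps (steps 10–21, then 22–24); the enyne branch (steps 1–9) joins at step 22.

Steps most likely to fail:

1. Step 23 (Proposed new method). What may go wrong: the acid may protonate the enol acetate instead of the diene; the acyloxyallyl cation may lose a proton again before it is captured; the cascade may stop after the first ring closure with loss of the acetyl group; or the face selectivity at C4 may be poor. The fallback uses known chemistry, sets out from 16 and 31 and comes back to the route at 36. Gold(I)-catalysed hydration of the alkyne of 16 (Ph3PAuNTf2, wet dioxane) would give methyl ketone F1. A TiCl4-mediated Mukaiyama-type aldol addition of the enol acetate of 31 to the ketone of F1 (acetyl lost as acetyl chloride), followed by acid-catalysed lactonisation of the tertiary alcohol onto the allyl ester (CSA, toluene), would give lactone aldehyde F2; the C4 epimers would have to be separated, and C3 can equilibrate through the aldehyde enol. Rh(I)-catalysed intramolecular hydroacylation of the 4-pentenal unit ([Rh(dppe)]ClO4) would close the C1–C2 bond to cyclopentanone F3. IBX dehydrogenation would give enone F4, Luche reduction from the convex face the C2 alcohol F5, and Ac2O/pyridine would return 36.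

2. Step 22. What may go wrong: hydration or oligomerisation of the enyne, acyl exchange with the enol acetate, or erosion of C11′ on a hindered α-aryl acid. The fallback sets out from 16 and 32 and comes back at 33. Methyl ketone F1 (made from 16 as above) would be converted with TBSOTf/Et3N into the cross-conjugated silyl dienol ether F6, and 32 with cyanuric fluoride/pyridine into acyl fluoride F7. Fluoride-catalysed O-acylation of F6 with F7 (Bu4N Ph3SiF2 cat., THF, −20 °C) would give 33.

3. Step 4. What may go wrong: weak 1,3-induction from the C10 methyl, so that the borane adds to both faces and the C7/C8 diastereomer forms. The fallback sets out from 8 and comes back at 9. Reagent-controlled Shi epoxidation of the isolated trisubstituted alkene would give epoxide F8, which fixes C8. DBU-induced opening through the ester α-protons would give the (E)-γ-hydroxy enoate F9. Hydroxyl-directed hydrogenation with Crabtree's catalyst would deliver hydrogen to C7 syn to the hydroxyl and return 9, which lactonises to 10 as in step 4.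

Further compounds
F1 | step 23 | (3aR,7S,8aS)-5-acetyl-7-methyl-3-methylidene-3,3a,4,7,8,8a-hexahydro-2H-cyclohepta[b]furan-2-one | C=C1C(=O)O[C@H]2C[C@H](C)C=C(C(C)=O)C[C@H]12
F2 | step 23 | ring-D δ-lactone with C2 aldehyde (C1–C2 bond not yet formed) | C=C1C(=O)O[C@H]2C[C@H](C)C=C(C[C@H]12)[C@@]1(C)OC(=O)[C@@H](c2ccc(CO[Si](c3ccccc3)(c3ccccc3)C(C)(C)C)c([C@H](C)CCCOC(C)=O)c2)C[C@H]1C=O
F3 | step 23 | C2 cyclopentanone with saturated C1–C5 (C1/C5 configuration not fixed, removed in the next step) | C=C1C(=O)O[C@H]2C[C@H](C)C3C(C[C@H]12)[C@@]1(C)OC(=O)[C@@H](c2ccc(CO[Si](c4ccccc4)(c4ccccc4)C(C)(C)C)c([C@H](C)CCCOC(C)=O)c2)C[C@H]1C3=O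
F4 | step 23 | C2 ketone of 36 (1(5)-en-2-one) | C=C1C(=O)O[C@H]2C[C@H](C)C3=C(C[C@H]12)[C@@]1(C)OC(=O)[C@@H](c2ccc(CO[Si](c4ccccc4)(c4ccccc4)C(C)(C)C)c([C@H](C)CCCOC(C)=O)c2)C[C@H]1C3=O
F5 | step 23 | C2 alcohol of 36 (2-deacetyl-36) | C=C1C(=O)O[C@H]2C[C@H](C)C3=C(C[C@H]12)[C@@]1(C)OC(=O)[C@@H](c2ccc(CO[Si](c4ccccc4)(c4ccccc4)C(C)(C)C)c([C@H](C)CCCOC(C)=O)c2)C[C@H]1[C@H]3O
F6 | step 22 | (3aR,7S,8aS)-5-[1-(tert-butyldimethylsilyloxy)ethenyl]-7-methyl-3-methylidene-3,3a,4,7,8,8a-hexahydro-2H-cyclohepta[b]furan-2-one | C=C1C(=O)O[C@H]2C[C@H](C)C=C(C(=C)O[Si](C)(C)C(C)(C)C)C[C@H]12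
F7 | step 22 | acyl fluoride of acid 32 | FC(=O)[C@@H](c1ccc(CO[Si](c2ccccc2)(c2ccccc2)C(C)(C)C)c([C@H](C)CCCOC(C)=O)c1)C/C=C\OC(C)=O
F8 | step 4 | 5,6-epoxide of 8 (oxygen on the face of the later C8–O bond) | COC(=O)C1=C[C@@H](C)C[C@@H]2O[C@]2(CC(=O)OCC)C1
F9 | step 4 | methyl (3S,5S,6E)-6-(2-ethoxy-2-oxoethylidene)-5-hydroxy-3-methylcyclohept-1-ene-1-carboxylate | COC(=O)C1=C[C@@H](C)C[C@H](O)/C(=C/C(=O)OCC)C1
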